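## Structural features

The target is a 2,3-trans dihydroflavonol: a benzo ring (ring A) fused to a 2,3-dihydropyran-4-one (ring C), with a 4-hydroxy-3-methoxyphenyl group (ring B) on C2. Ring A is fully differentiated: 5-OH hydrogen-bonded to the C4 carbonyl, 7-OMe, and a prenyl group at C8 wedged between O1 and the 7-methoxy group. The two stereocentres, C2 (R, benzylic ether carbon) and C3 (R, carbinol α to the ketone), are adjacent and trans. Fragile elements are the trisubstituted prenyl alkene (electrophilic oxidants, strong acid), the β-aryloxy ketone (retro-oxa-Michael opening, which epimerises C2), the α-ketol (enolisation, air oxidation to the flavonol) and the electron-rich rings. The real difficulty is to oxygenate C3 and C4 with absolute and relative control without touching the prenyl alkene, and to place the methyl ether, the ring oxygen and the prenyl group on ring A without regiochemical ambiguity. The key step uses the fact that C3 (OH) and C4 (C=O) are neighbouring oxygenated carbons, reachable from a C3=C4 alkene of a 2-aryl-2H-chromene. That alkene is cis-disubstituted and conjugated with ring A, the class an oxo-manganese salen species prefers over an isolated trisubstituted alkene. The flavene precursor is 2S and the target 2R with the same spatial arrangement at C2; only the CIP ranking of C3 changes. All structures were checked and are stereochemically consistent.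

## Logic of the disconnections

23 ⇒ 22. The two O–CH2 bonds of the acetal protecting groups on O5 and O4' are cut. The phenols must stay masked through hydride, organolithium and hypochlorite chemistry. The final acid step is tolerable because the prenyl group in 22 has O1 and OMe as neighbours, so it cannot cyclise onto a free phenol.

22 ⇒ 20. The C4 carbonyl is traced back to the benzylic C4–O bond of an oxirane. Only that bond ionises (three oxygen donors on ring A), so an oxygen nucleophile that later leaves as a sulfide converts C4 into the ketone while the C3–O bond is never broken. Two functional groups collapse into one. The forward step must capture the C4 cation faster than it rearranges, and must not epimerise C3.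

20 ⇒ 19 (key disconnection). The C3–O and C4–O bonds are cut. Both oxygens and two stereocentres disappear and only C2 remains stereogenic. The forward step must choose C3=C4 over the prenyl alkene and the face anti to the C2 aryl group. The bis-acetal protection of 19 is kept: the para-alkoxy group on ring B is needed for aryl transfer, and both ethers survive hydride and pH 11 hypochlorite. Because 20 is very acid-labile, it is not chromatographed.

19 ⇒ 12 + 18. The C2–C1' bond is cut, which splits the molecule into its ring A and ring B halves; C2 becomes an acetal carbon whose configuration is irrelevant. The forward step must transfer the aryl group enantioselectively to a benzopyrylium ion. For that the boron reagent needs exchangeable alkoxy groups, since a pinacol ester would not let the chiral diol onto boron. Hence 18 is made in the flask from 17.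

17 ⇒ 14 ⇒ 13. The C–B bond is traced to a C–Br bond and the O–CH2 bond to the free phenol.

12 ⇒ 10 ⇒ 7. The C2–OEt bond of 12 is cut back to the lactone carbonyl of 10. In 10 the C3=C4 bond (olefination) and the O1–C2 acyl bond (lactonisation) are cut, which leads to 8. The C8–CH2 bond of 8 is reconnected to oxygen by a [3,3] shift, which gives 7. An ortho-Claisen from a tertiary allyl ether puts the normal prenyl group on the only free ortho carbon and liberates exactly the phenol that becomes O1. A para-Claisen–Cope from a prenyl ether would liberate the wrong phenol.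

7 ⇒ 3 + 6, and 6 ⇒ 4. The tertiary O–C bond is cut, and the carbonate C–O bond of 6.

3 ⇒ 2 ⇒ 1. The O–CH2 bond and then the O–CH3 bond are cut. Because 2 is symmetric, mono-protection has no regiochemical issue. The methylation of 1 is directed to the para hydroxyl by acidity.

## Other disconnections considered

Alternative 1: The cut is C2–C3. In the forward sense a confined chiral Brønsted acid would ionise the mixed aryl methyl acetal A2 to an O-aryl oxocarbenium ion at C2, which C3 of the ortho enediol bis-silyl ether attacks in a 6-endo Mukaiyama-type closure to give the tris-silyl ether A1.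
- In favour: ring C and both stereocentres arise in one C–C bond-forming step from a precursor with no stereocentre that matters. No oxidant is used, so on chemoselectivity towards the prenyl alkene this plan is better than the chosen one. A1 needs only fluoride to reach 23, which is at least equal to an acid deprotection.
- Against: ionisation of A2 can expel the ring A phenoxide instead of methanol, which cuts the tether. A strong acid meets a trisubstituted alkene and an enol silane that can be protodesilylated. Both centres and the enol geometry would have to be controlled by the catalyst alone, on a substrate class without close precedent.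
- Comparison: structurally more convergent at the ring-forming stage. Mechanistically it rests on one speculative step, where the chosen plan rests on two documented catalytic asymmetric reactions. In step count no shorter, because A2 carries the same ring A regiochemical problem plus an α-oxygenated acyl side chain.

Alternative 2: The cut is C3–C4. SmI2 would reduce the ring A aldehyde of dialdehyde A4 to a ketyl that adds to the tethered α-aryloxy aldehyde, closing ring C as the samarium-bridged cis-3,4-diol A3.
- In favour: the prenyl alkene is inert to SmI2, so this plan is better on alkene chemoselectivity. The ring A half could be taken from 8, which is equal in economy for that fragment. A3 would be oxidised at the benzylic carbinol to 22, so the end game is equal.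
- Against: C2 of A4 is α to an aldehyde and carries both an aryl and an aryloxy group, so it can racemise by enolisation. α-Aryloxy carbonyl compounds are prone to reductive C–O cleavage by SmI2. The 2,3-trans relationship would depend on a cyclic transition state that the bulky ring A may distort. One more oxidation step is needed after the closure.
- Comparison: in the chosen plan C2 sits in a configurationally stable ether before any oxidation. The step count is equal or one higher for this alternative.

Alternative 3: The cut is O1–C8a. The C2 alkoxide of the anti keto diol A6 would displace fluoride ortho to the ketone (SNAr via a Meisenheimer complex, 6-exo) to give A5 with retention at both centres.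
- In favour: both stereocentres come from acyclic aldol-type chemistry before ring closure. No alkene oxidation is needed and no light- or acid-labile intermediate appears, which is better than the chosen plan on handling. The ring A alkoxy groups are meta to fluorine and do not deactivate the substitution. A5 differs from 22 only by a silyl group, so the end game is equal.
- Against: A6 is a β-hydroxy ketone, whose alkoxide can undergo retro-aldol cleavage, epimerise the α-carbon, or pass its silyl group between the two oxygens (after which the wrong oxygen would close a five-membered ring). The fluorine is flanked by the prenyl group. The pentasubstituted fluoroarene transfers the ring A regiochemical problem to a less accessible starting material.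
- Comparison: mechanistically reliable in the ring closure itself, but clearly longer, and less secure in the basic step than the chosen oxidation sequence.

Key step: step 10

Assumption: the (S,S) antipode of the salen complex is taken as matched, because its known sense with 2,2-dialkyl-2H-chromenes (3S,4S oxide) coincides with attack anti to the aryl group of (2S)-19; the antipode of the tartaric diamide that gives (2S)-19 is to be fixed in a first run.

## Route

Step 1
Reactants: 1 2,4,6-trihydroxybenzaldehyde
Product: 2 2,6-dihydroxy-4-methoxybenzaldehyde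
Conditions: Me2SO4 (1.0 equiv), K2CO3 (1.0 equiv), acetone, 0 → 20 °C
Reagents that add atoms: dimethyl sulfate, COS(=O)(=O)OC
Why: Williamson O-methylation under acidity control; the para hydroxyl is the most acidic and is not tied up in a hydrogen bond to the aldehyde, and the hard electrophile in acetone favours O- over C-alkylation.

Step 2
Reactants: 2 2,6-dihydroxy-4-methoxybenzaldehyde
Product: 3 2-hydroxy-4-methoxy-6-(methoxymethoxy)benzaldehyde
Conditions: MOMCl (1.1 equiv), i-Pr2NEt (1.5 equiv), CH2Cl2, 0 °C
Reagents that add atoms: chloromethyl methyl ether, COCCl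
Why: Acetal protection of one of two equivalent phenols; after the first alkylation the remaining hydroxyl is locked in the hydrogen bond to the aldehyde and reacts much more slowly, so mono-protection should be clean.

Step 3
Reactants: 4 2-methylbut-3-en-2-ol
Product: 6 tert-butyl 2-methylbut-3-en-2-yl carbonate, via lithium alkoxide 5 (not isolated)
Conditions: n-BuLi (1.0 equiv), THF, −78 → 0 °C; Boc2O (1.05 equiv), 0 → 20 °C
Reagents that add atoms: di-tert-butyl dicarbonate, CC(C)(C)OC(=O)OC(=O)OC(C)(C)C
Why: Acylation of a tertiary alkoxide by the anhydride; a standard preparation of tertiary allylic carbonates.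

Step 4
Reactants: 3 2-hydroxy-4-methoxy-6-(methoxymethoxy)benzaldehyde; 6 tert-butyl 2-methylbut-3-en-2-yl carbonate
Product: 7 4-methoxy-2-(methoxymethoxy)-6-[(2-methylbut-3-en-2-yl)oxy]benzaldehyde
Conditions: Pd(PPh3)4 (3 mol%), 6 (1.5 equiv), THF, 0 → 20 °C
Reagents that add atoms: none
Why: Decarboxylative Tsuji–Trost etherification: zerovalent palladium ionises the carbonate, the released tert-butoxide deprotonates the phenol, and the phenoxide attacks the more substituted allyl terminus under kinetic control to give the tertiary ether. The palladium is removed before heating so that the ether cannot isomerise to the linear prenyl ether.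

Step 5
Reactants: 7 4-methoxy-2-(methoxymethoxy)-6-[(2-methylbut-3-en-2-yl)oxy]benzaldehyde
Product: 10 7-methoxy-5-(methoxymethoxy)-8-(3-methylbut-2-en-1-yl)-2H-chromen-2-one, via prenyl salicylaldehyde 8 (not isolated), via hydroxycinnamate ester 9 (not isolated)
Conditions: PhNEt2, 130 °C; then Ph3P=CHCO2Et (1.5 equiv), 200 °C
Reagents that add atoms: ethyl (triphenylphosphoranylidene)acetate, CCOC(=O)C=P(c1ccccc1)(c1ccccc1)c1ccccc1
Why: Aromatic Claisen rearrangement to the only free ortho carbon turns the tertiary allyl ether into the normal prenyl group and frees the phenol next to it; Wittig olefination of the aldehyde and thermal lactonisation of the (Z)-cinnamate then give the coumarin, as in the classical synthesis of 5,7-dialkoxy-8-prenylcoumarins from such salicylaldehydes.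

Step 6
Reactants: 10 7-methoxy-5-(methoxymethoxy)-8-(3-methylbut-2-en-1-yl)-2H-chromen-2-one
Product: 12 2-ethoxy-7-methoxy-5-(methoxymethoxy)-8-(3-methylbut-2-en-1-yl)-2H-chromene (racemic at the acetal carbon), via lactol 11 (not isolated)
Conditions: i-Bu2AlH (1.2 equiv), CH2Cl2, −78 °C; aq. KNaC4H4O6 work-up; crude 11, EtOH, PPTS (5 mol%), 20 °C; Et3N quench
Reagents that add atoms: ethanol, CCO
Why: Half-reduction of the lactone to the lactol through the stable tetrahedral aluminate at −78 °C, then acid-catalysed acetalisation through the strongly stabilised 5,7-dioxygenated benzopyrylium ion; the acetal ethers survive pyridinium tosylate in ethanol.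

Step 7
Reactants: 13 4-bromo-2-methoxyphenol
Product: 14 4-bromo-2-methoxy-1-(methoxymethoxy)benzene
Conditions: MOMCl (1.2 equiv), i-Pr2NEt (1.5 equiv), CH2Cl2, 0 → 20 °C
Reagents that add atoms: chloromethyl methyl ether, COCCl
Why: Acetal protection of the phenol, so that the later aryllithium is not quenched and the para oxygen stays electron-donating for aryl transfer.

Step 8
Reactants: 14 4-bromo-2-methoxy-1-(methoxymethoxy)benzene
Product: 17 [3-methoxy-4-(methoxymethoxy)phenyl]boronic acid, via aryllithium 15 (not isolated), via lithium triisopropoxyborate 16 (not isolated)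
Conditions: n-BuLi (1.05 equiv), THF, −78 °C; B(Oi-Pr)3 (1.5 equiv), −78 → 0 °C; aq. HCl to pH 5, 0 °C
Reagents that add atoms: triisopropyl borate, CC(C)OB(OC(C)C)OC(C)C; water, O
Why: Bromine–lithium exchange, trapping with the hindered borate (which limits double addition) and mild hydrolysis; the brief cold work-up at pH 5 spares the acetal ether.

Step 9
Reactants: 12 2-ethoxy-7-methoxy-5-(methoxymethoxy)-8-(3-methylbut-2-en-1-yl)-2H-chromene; 17 [3-methoxy-4-(methoxymethoxy)phenyl]boronic acid
Product: 19 (2S)-7-methoxy-2-[3-methoxy-4-(methoxymethoxy)phenyl]-5-(methoxymethoxy)-8-(3-methylbut-2-en-1-yl)-2H-chromene, via diethyl boronate 18 (not isolated)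
Conditions: 17, EtOH, 3 Å MS, 60 °C, evaporation (18, 1.5 equiv); 12, N,N'-dibenzyl-2,3-dihydroxybutanediamide (one antipode, 10 mol%), Ce(OTf)4 (5 mol%), EtOAc, −40 → 4 °C, dark
Reagents that add atoms: none
Why: Chiral-diol/Lewis-acid-catalysed addition of an aryl boronate to a 2-alkoxy-2H-chromene (Petasis-type): the acetal ionises to the benzopyrylium ion, the tartaric diamide exchanges onto boron in place of the ethoxides, and the chiral boronate complex delivers the electron-rich aryl group to C2 within the ion pair. The diol antipode sets C2 as S; low temperature suppresses the uncatalysed racemic pathway and darkness prevents oxa-6π ring opening.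

Step 10
Reactants: 19 (2S)-7-methoxy-2-[3-methoxy-4-(methoxymethoxy)phenyl]-5-(methoxymethoxy)-8-(3-methylbut-2-en-1-yl)-2H-chromene
Product: 20 (2R,3S,4S)-3,4-epoxy-7-methoxy-2-[3-methoxy-4-(methoxymethoxy)phenyl]-5-(methoxymethoxy)-8-(3-methylbut-2-en-1-yl)chromane (oxirane oxygen anti to the C2 aryl group)
Conditions: (S,S)-(salen)MnCl [(S,S)-N,N'-bis(3,5-di-tert-butylsalicylidene)-1,2-cyclohexanediaminomanganese chloride] (5 mol%), 4-phenylpyridine N-oxide (20 mol%), aq. NaOCl (1.5 equiv, Na2HPO4 buffer, pH 11.3), CH2Cl2, 0 °C, dark; cold extraction, K2CO3, pad of basic Al2O3, no chromatography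
Reagents that add atoms: sodium hypochlorite, [Na+].[O-]Cl
Why: NaOCl oxidises the trivalent manganese salen chloride to an oxo-manganese (pentavalent) species that approaches the C3=C4 bond side-on and transfers oxygen, first to C3 (leaving a benzylic radical at C4 stabilised by ring A) and then by collapse onto C4; the closest known reaction is the Jacobsen–Katsuki epoxidation of 2,2-dialkyl-2H-chromenes with the same catalyst, hypochlorite and a pyridine N-oxide donor ligand. No ring of the flavan skeleton is closed; the only ring formed is the oxirane, by this stepwise [2+1] oxygen-atom transfer, and its cis fusion is enforced by the six-membered ring C. C3 and C4 are set together by the face of approach: the C2 aryl group shields its own face, and the (S,S) antipode, whose sense with 2,2-dialkylchromenes corresponds to the 3S,4S oxide, adds on the same open face, so substrate and catalyst are matched and the 2,3-trans oxide should result. The step needs chemoselectivity for C3=C4 over the prenyl alkene: oxo-manganese salen species select cis-disubstituted aryl-conjugated alkenes and are slow with isolated trisubstituted ones, and here C3=C4 is further activated by the three oxygen donors of ring A. Aryl ethers are not chlorinated at pH 11.3, and the buffered basic medium, 0 °C and exclusion of light protect both the acid-labile epoxide and the configuration of C2. Any residual (2R) flavene is mismatched and reacts more slowly, so the step should also raise the enantiomeric purity. The product is carried on at once.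

Step 11
Reactants: 20 (2R,3S,4S)-3,4-epoxy-7-methoxy-2-[3-methoxy-4-(methoxymethoxy)phenyl]-5-(methoxymethoxy)-8-(3-methylbut-2-en-1-yl)chromane
Product: 22 (2R,3R)-3-hydroxy-7-methoxy-2-[3-methoxy-4-(methoxymethoxy)phenyl]-5-(methoxymethoxy)-8-(3-methylbut-2-en-1-yl)-2,3-dihydro-4H-chromen-4-one, via alkoxysulfonium mesylate 21 (not isolated)
Conditions: DMSO (10 equiv), MsOH (1.05 equiv), CH2Cl2, −40 °C; then Et3N (4 equiv), −40 → 20 °C
Reagents that add atoms: dimethyl sulfoxide, CS(C)=O
Why: Acid-promoted opening of the epoxide by DMSO at the benzylic C4 (the only position that can ionise), then Kornblum/Swern-type collapse of the alkoxysulfonium ylide to the C4 ketone and dimethyl sulfide. The C3–O bond is never broken, so C3 keeps its configuration, and the cold, briefly basic finish should not enolise the α-ketol.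

Step 12
Reactants: 22 (2R,3R)-3-hydroxy-7-methoxy-2-[3-methoxy-4-(methoxymethoxy)phenyl]-5-(methoxymethoxy)-8-(3-methylbut-2-en-1-yl)-2,3-dihydro-4H-chromen-4-one
Product: 23 (2R,3R)-3,5-dihydroxy-2-(4-hydroxy-3-methoxyphenyl)-7-methoxy-8-(3-methylbut-2-en-1-yl)-2,3-dihydro-4H-chromen-4-one
Conditions: HCl (3 M aq.)–MeOH 1:10, 40 °C
Reagents that add atoms: none
Why: Acid-catalysed transacetalisation of both aryl acetal ethers to methanol, the 5-O one assisted by the neighbouring carbonyl. The prenyl group has no free ortho hydroxyl and cannot cyclise, and the 2,3-trans isomer is the thermodynamic one, so the stereocentres should persist.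

## Compound list

1 | 2,4,6-trihydroxybenzaldehyde | O=Cc1c(O)cc(O)cc1O | starting material
2 | 2,6-dihydroxy-4-methoxybenzaldehyde | COc1cc(O)c(C=O)c(O)c1 | intermediate
3 | 2-hydroxy-4-methoxy-6-(methoxymethoxy)benzaldehyde | COCOc1cc(OC)cc(O)c1C=O | intermediate
4 | 2-methylbut-3-en-2-ol | C=CC(C)(C)O | starting material
5 | lithium 2-methylbut-3-en-2-olate | [Li+].C=CC(C)(C)[O-] | intermediate
6 | tert-butyl 2-methylbut-3-en-2-yl carbonate | C=CC(C)(C)OC(=O)OC(C)(C)C | intermediate
7 | 4-methoxy-2-(methoxymethoxy)-6-[(2-methylbut-3-en-2-yl)oxy]benzaldehyde | C=CC(C)(C)Oc1cc(OC)cc(OCOC)c1C=O | intermediate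
8 | 2-hydroxy-4-methoxy-6-(methoxymethoxy)-3-(3-methylbut-2-en-1-yl)benzaldehyde | COCOc1cc(OC)c(CC=C(C)C)c(O)c1C=O | intermediate
9 | ethyl (Z)-3-[2-hydroxy-4-methoxy-6-(methoxymethoxy)-3-(3-methylbut-2-en-1-yl)phenyl]prop-2-enoate | CCOC(=O)/C=C\c1c(O)c(CC=C(C)C)c(OC)cc1OCOC | intermediate
10 | 7-methoxy-5-(methoxymethoxy)-8-(3-methylbut-2-en-1-yl)-2H-chromen-2-one | COCOc1cc(OC)c(CC=C(C)C)c2OC(=O)C=Cc12 | intermediate
11 | 7-methoxy-5-(methoxymethoxy)-8-(3-methylbut-2-en-1-yl)-2H-chromen-2-ol (racemic lactol) | COCOc1cc(OC)c(CC=C(C)C)c2OC(O)C=Cc12 | intermediate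
12 | 2-ethoxy-7-methoxy-5-(methoxymethoxy)-8-(3-methylbut-2-en-1-yl)-2H-chromene (racemic acetal) | CCOC1C=Cc2c(OCOC)cc(OC)c(CC=C(C)C)c2O1 | intermediate
13 | 4-bromo-2-methoxyphenol | COc1cc(Br)ccc1O | starting material
14 | 4-bromo-2-methoxy-1-(methoxymethoxy)benzene | COCOc1ccc(Br)cc1OC | intermediate
15 | [3-methoxy-4-(methoxymethoxy)phenyl]lithium | [Li]c1ccc(OCOC)c(OC)c1 | intermediate
16 | lithium triisopropoxy[3-methoxy-4-(methoxymethoxy)phenyl]borate | [Li+].CC(C)O[B-](OC(C)C)(OC(C)C)c1ccc(OCOC)c(OC)c1 | intermediate
17 | [3-methoxy-4-(methoxymethoxy)phenyl]boronic acid | COCOc1ccc(B(O)O)cc1OC | intermediate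
18 | diethyl [3-methoxy-4-(methoxymethoxy)phenyl]boronate | CCOB(OCC)c1ccc(OCOC)c(OC)c1 | intermediate
19 | (2S)-7-methoxy-2-[3-methoxy-4-(methoxymethoxy)phenyl]-5-(methoxymethoxy)-8-(3-methylbut-2-en-1-yl)-2H-chromene | COc1cc([C@H]2Oc3c(CC=C(C)C)c(OC)cc(OCOC)c3C=C2)ccc1OCOC | intermediate
20 | (2R,3S,4S)-3,4-epoxy-7-methoxy-2-[3-methoxy-4-(methoxymethoxy)phenyl]-5-(methoxymethoxy)-8-(3-methylbut-2-en-1-yl)chromane, oxirane oxygen anti to the C2 aryl group | COc1cc([C@H]2Oc3c(CC=C(C)C)c(OC)cc(OCOC)c3[C@@H]4O[C@@H]42)ccc1OCOC | intermediate
21 | dimethylsulfonio-oxy derivative at C4 of the 2,3-trans-flavan-3-ol (3,4-trans isomer shown), methanesulfonate salt | COc1cc([C@H]2Oc3c(CC=C(C)C)c(OC)cc(OCOC)c3[C@@H](O[S+](C)C)[C@@H]2O)ccc1OCOC.CS(=O)(=O)[O-] | intermediate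
22 | (2R,3R)-3-hydroxy-7-methoxy-2-[3-methoxy-4-(methoxymethoxy)phenyl]-5-(methoxymethoxy)-8-(3-methylbut-2-en-1-yl)-2,3-dihydro-4H-chromen-4-one | COc1cc([C@H]2Oc3c(CC=C(C)C)c(OC)cc(OCOC)c3C(=O)[C@@H]2O)ccc1OCOC | intermediate
23 | (2R,3R)-3,5-dihydroxy-2-(4-hydroxy-3-methoxyphenyl)-7-methoxy-8-(3-methylbut-2-en-1-yl)-2,3-dihydro-4H-chromen-4-one | COc1cc([C@H]2Oc3c(CC=C(C)C)c(OC)cc(O)c3C(=O)[C@@H]2O)ccc1O | target

## Step count and least certain steps

Total: 12 steps. Longest linear sequence: 9 steps (steps 1, 2, 4, 5, 6, 9, 10, 11, 12).

**Step 10 (key step).** The most likely failure is loss of chemoselectivity once conversion is pushed: oxygen transfer to the prenyl alkene or to the doubly activated C2–H bond, together with premature opening of the very labile oxide by chloride or water. Opening at C4 alone is tolerable, since it leaves the right oxidation pattern.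

Fallback: the prenyl alkene is replaced by an allyl group during the oxidation and restored afterwards. It sets out from 3 and comes back at 22.
- O-Allylation of 3 (allyl bromide, K2CO3, acetone) would give 2-(allyloxy)-4-methoxy-6-(methoxymethoxy)benzaldehyde F1.
- Ortho-Claisen rearrangement (PhNEt2, 190 °C) would give 3-allyl-2-hydroxy-4-methoxy-6-(methoxymethoxy)benzaldehyde F2.
- Wittig olefination and lactonisation as in step 5 would give 8-allyl-7-methoxy-5-(methoxymethoxy)-2H-chromen-2-one F3.
- Reduction and acetalisation as in step 6 would give 8-allyl-2-ethoxy-7-methoxy-5-(methoxymethoxy)-2H-chromene F4.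
- Arylation with 18 as in step 9 would give the (2S)-8-allyl-2-aryl-2H-chromene F5.
- The same salen epoxidation, for which a monosubstituted alkene is the poorest substrate class, would give the 8-allyl 3,4-epoxyflavan F6.
- DMSO oxidation as in step 11 would give the 8-allyl dihydroflavonol bis-acetal ether F7.
- Cross-metathesis with 2-methylbut-2-ene (second-generation Grubbs catalyst, RuCl2(H2IMes)(PCy3)(=CHPh), CH2Cl2, 40 °C) would install the prenyl terminus and rejoin the route at 22.

**Step 9.** The most likely failure is erosion of enantioselectivity by a racemic background pathway: the 5,7-dioxygenated acetal ionises so easily that aryl transfer from boron not bound to the chiral diol can compete.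

Fallback: a resolution replaces the asymmetric C–C bond formation. From 12 and 17, an achiral zerovalent nickel coupling (Ni(cod)2, PPh3, dioxane, 20 °C) would give the racemic 2-aryl-2H-chromene F8. Submitted to step 10, the (S,S) catalyst would consume the matched (2S) enantiomer first (kinetic resolution of a racemic chromene by asymmetric epoxidation). At partial conversion 20 is reached and the route rejoined there, at the cost of half the material.

**Step 11.** The most likely failure is partitioning of the C4 cation into a 1,2-hydride shift (Meinwald-type, towards the 3-ketone) or proton loss before DMSO captures it, or collapse of the ylide to a methylthiomethyl ether of the C3 hydroxyl.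

Fallback: from 20, hydrolytic opening (THF–H2O, pH 7 phosphate buffer) would give the 2,3-trans-flavan-3,4-diol bis-acetal ether F9 (3,4-trans with its C4 epimer). Selective oxidation of the electron-rich benzylic carbinol with DDQ (dioxane, 20 °C) would then come back to the route at 22.

**Step 4.** The most likely failure is attack at the less substituted allyl terminus, or palladium-mediated isomerisation to the linear prenyl ether, which would later rearrange to the wrong carbon; the hydrogen-bonded phenol may also react slowly.

Fallback: from 3, copper-catalysed alkylation with 3-chloro-3-methylbut-1-yne (CuCl2 cat., DBU, MeCN, 0 °C) would give 4-methoxy-2-(methoxymethoxy)-6-[(2-methylbut-3-yn-2-yl)oxy]benzaldehyde F10. Semi-hydrogenation (H2, Pd/CaCO3 poisoned with Pb(OAc)2, quinoline, EtOAc) would return to the route at 7.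

**Step 1.** The most likely failure is over-methylation to the 4,6-dimethyl ether, or C-methylation of the phloroglucinol-type anion.

Fallback: chelation-controlled cleavage of the two ortho methyl ethers of 2,4,6-trimethoxybenzaldehyde F11 (AlCl3, 3.5 equiv, CH2Cl2, 0 → 40 °C) would reach 2, where the route is rejoined.

## Further compounds

F1 | step 10 | 2-(allyloxy)-4-methoxy-6-(methoxymethoxy)benzaldehyde | C=CCOc1cc(OC)cc(OCOC)c1C=O
F2 | step 10 | 3-allyl-2-hydroxy-4-methoxy-6-(methoxymethoxy)benzaldehyde | COCOc1cc(OC)c(CC=C)c(O)c1C=O
F3 | step 10 | 8-allyl-7-methoxy-5-(methoxymethoxy)-2H-chromen-2-one | COCOc1cc(OC)c(CC=C)c2OC(=O)C=Cc12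
F4 | step 10 | 8-allyl-2-ethoxy-7-methoxy-5-(methoxymethoxy)-2H-chromene (racemic acetal) | CCOC1C=Cc2c(OCOC)cc(OC)c(CC=C)c2O1
F5 | step 10 | (2S)-8-allyl-7-methoxy-2-[3-methoxy-4-(methoxymethoxy)phenyl]-5-(methoxymethoxy)-2H-chromene | COc1cc([C@H]2Oc3c(CC=C)c(OC)cc(OCOC)c3C=C2)ccc1OCOC
F6 | step 10 | (2R,3S,4S)-8-allyl-3,4-epoxy-7-methoxy-2-[3-methoxy-4-(methoxymethoxy)phenyl]-5-(methoxymethoxy)chromane | COc1cc([C@H]2Oc3c(CC=C)c(OC)cc(OCOC)c3[C@@H]4O[C@@H]42)ccc1OCOC
F7 | step 10 | (2R,3R)-8-allyl-3-hydroxy-7-methoxy-2-[3-methoxy-4-(methoxymethoxy)phenyl]-5-(methoxymethoxy)-2,3-dihydro-4H-chromen-4-one | COc1cc([C@H]2Oc3c(CC=C)c(OC)cc(OCOC)c3C(=O)[C@@H]2O)ccc1OCOC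
F8 | step 9 | racemic 7-methoxy-2-[3-methoxy-4-(methoxymethoxy)phenyl]-5-(methoxymethoxy)-8-(3-methylbut-2-en-1-yl)-2H-chromene | COc1cc(C2Oc3c(CC=C(C)C)c(OC)cc(OCOC)c3C=C2)ccc1OCOC
F9 | step 11 | 2,3-trans-3,4-trans-7-methoxy-2-[3-methoxy-4-(methoxymethoxy)phenyl]-5-(methoxymethoxy)-8-(3-methylbut-2-en-1-yl)chromane-3,4-diol (2R,3S,4R) | COc1cc([C@H]2Oc3c(CC=C(C)C)c(OC)cc(OCOC)c3[C@@H](O)[C@@H]2O)ccc1OCOC
F10 | step 4 | 4-methoxy-2-(methoxymethoxy)-6-[(2-methylbut-3-yn-2-yl)oxy]benzaldehyde | C#CC(C)(C)Oc1cc(OC)cc(OCOC)c1C=O
F11 | step 1 | 2,4,6-trimethoxybenzaldehyde | COc1cc(OC)c(C=O)c(OC)c1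
A1 | alternative 1 | 3,5,4'-tris-O-(tert-butyldimethylsilyl) ether of 23 | COc1cc([C@H]2Oc3c(CC=C(C)C)c(OC)cc(O[Si](C)(C)C(C)(C)C)c3C(=O)[C@@H]2O[Si](C)(C)C(C)(C)C)ccc1O[Si](C)(C)C(C)(C)C
A2 | alternative 1 | mixed aryl methyl acetal of the ring B aldehyde with the ring A phenol bearing an ortho (Z)-1,2-bis(tert-butyldimethylsilyloxy)vinyl group (acetal carbon not defined) | COC(Oc1c(CC=C(C)C)c(OC)cc(O[Si](C)(C)C(C)(C)C)c1/C(O[Si](C)(C)C(C)(C)C)=C/O[Si](C)(C)C(C)(C)C)c1ccc(O[Si](C)(C)C(C)(C)C)c(OC)c1
A3 | alternative 2 | 2,3-trans-3,4-cis-flavan-3,4-diol, 5,4'-bis(methoxymethyl) ether | COc1cc([C@H]2Oc3c(CC=C(C)C)c(OC)cc(OCOC)c3[C@H](O)[C@@H]2O)ccc1OCOC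
A4 | alternative 2 | (R)-2-[2-formyl-5-methoxy-3-(methoxymethoxy)-6-(3-methylbut-2-en-1-yl)phenoxy]-2-[3-methoxy-4-(methoxymethoxy)phenyl]acetaldehyde | COc1cc([C@H](C=O)Oc2c(CC=C(C)C)c(OC)cc(OCOC)c2C=O)ccc1OCOC
A5 | alternative 3 | 3-O-(tert-butyldimethylsilyl) ether of 22 | COc1cc([C@H]2Oc3c(CC=C(C)C)c(OC)cc(OCOC)c3C(=O)[C@@H]2O[Si](C)(C)C(C)(C)C)ccc1OCOC
A6 | alternative 3 | (2R,3R)-2-(tert-butyldimethylsilyloxy)-1-[2-fluoro-4-methoxy-6-(methoxymethoxy)-3-(3-methylbut-2-en-1-yl)phenyl]-3-hydroxy-3-[3-methoxy-4-(methoxymethoxy)phenyl]propan-1-one | COc1cc([C@@H](O)[C@@H](O[Si](C)(C)C(C)(C)C)C(=O)c2c(F)c(CC=C(C)C)c(OC)cc2OCOC)ccc1OCOC
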